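(The constants are assumed, and the outcome is calculated.)

How much faster did the target form at 30% conversion when I charged more free catalyst?

    starting material + catalyst intermediate B → catalyst intermediate C (k1 = 20 M⁻¹ s⁻¹)
    partner → decomposed reagent (k2 = 0.068 s⁻¹)
    catalyst intermediate A ⇌ catalyst intermediate B (K3 = 12, k3 = 1.7 s⁻¹)
    partner + free catalyst → catalyst intermediate A (k4 = 500 M⁻¹ s⁻¹)
    catalyst intermediate C → by-product + catalyst intermediate D (k5 = 1.2 s⁻¹)
    catalyst intermediate D ⇌ free catalyst + target (K6 = 0.035 M, k6 = 1.6 s⁻¹)
    gas ⇌ partner, rate k7*(csat - [partner]) (k7 = 0.025 s⁻¹, csat = 6.9 mM)
starting material 0.10 M; gas 6.9 mM (held); free catalyst 1.0 mM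
- factor on the rate of making target when 30% of the starting material are converted if free catalyst is charged twice over
- factor on the rate when 30% of the starting material are converted if free catalyst is charged at 10 mM instead

I followed one dissolved partner molecule. It had 3 exits: capture by free catalyst, decomposition at 0.068 s⁻¹, or return to the gas at 0.025 s⁻¹. Capture matched the other two exits together at a free catalyst level of 0.186 mM. This half-capture level, much like a Michaelis constant, gives the capture chance as free catalyst over free catalyst plus that level. Partner entered at about 0.0104 M min⁻¹, so I took the rate of making target as that supply times the chance.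

Part of the charge stood outside free catalyst, though. I took the release of target as near balance at 0.0300 M target, so free catalyst plus catalyst intermediate D came to 1.86 times free catalyst, a product inhibition. I also gave the cycle a transit of 2.76 s, the sum of its inverse step rates. Balancing each charge against both gave a small table.

With 1.0 mM charged, free catalyst was 0.368 mM and the chance 0.664.
With 2.00 mM charged, they were 0.866 mM and 0.823.
With 10 mM charged, they were 5.14 mM and 0.965.

Reading down the free catalyst column, the doubled charge gave 2.35 times the free catalyst, more than in proportion. The chance column rose less, so I committed to a factor of 1.24. The last row gave 1.45.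

The forecast gave 1.24 (1.15 to 1.35) and 1.46 (1.33 to 1.6), holding that “extra catalyst mainly diverts more of the gas-transfer supply”.

The simulation gave 1.23 for the doubled charge and 1.35 for 10 mM. In the flask charged with 1.0 mM, target formed at 0.00681 M min⁻¹ at that conversion, which is 0.655 of the partner supply. In the flask charged with 10 mM, the rate at that conversion was 0.884 of the supply, less than the capture chance that the half-capture level gave for 5.14 mM free catalyst, 0.965.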